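**Retrosynthetic overview**

1. The C2–C1' bond is made late by a ligand-controlled palladium-catalysed 1,4-addition of ring-B boronic acid 13 to 8-prenylchromone 21, which sets (2S); two MOM groups are then removed. Rings A and C come from 5,7-dihydroxychromone, with the C8 prenyl group installed by a Claisen–Cope rearrangement.
2. Ring D (the 2,2-dimethyl-2H-pyran on ring B) is cut at O–C(CH3)2 to an ortho-quinone methide, and this is traced through a benzoxete back to an aryne across C3'–C4' of ring B plus prenal. One operation puts O on C4', C on C3' and closes ring D.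
3. Enabling feature: ring D is fused through its oxygen and its vinylic C4 to two adjacent ring-B carbons (C4' and C3') and is the closed valence isomer of a 1-oxatriene. C5', beside the oxygen-bearing carbon, carries carbon, so a boron placed there can steer the aryne addition and then become the prenyl group.
4. After the key step the C5' boron is exchanged for prenyl (Suzuki–Miyaura allylation) and the C1' chlorine for B(OH)2.
5. Ring order: rings A, B and C are bought; ring D is the only ring formed (step 3).

Key step: step 3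

Remark: the sense of induction in step 10 is taken from the usual model for pyridine–oxazoline palladium catalysts, in which the (S)-ligand gives (2R)-2-arylchromanones, so the (R)-ligand is specified; if the sense proved opposite, the (S)-ligand would be used.

**Route**

Step 1
Reactants: 1 2,6-dibromo-4-chlorophenol
Product: 4 2-bromo-4-chloro-6-(trimethylsilyl)phenyl trifluoromethanesulfonate, via aryl trimethylsilyl ether 2 (not isolated), via lithium silylphenolate 3 (not isolated)
Conditions: HMDS, THF, 65 °C, then evaporation; n-BuLi (1.05 equiv), THF, −78 °C; Tf2O, −78 °C to rt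
Reagents that add atoms: hexamethyldisilazane C[Si](C)(C)N[Si](C)(C)C; trifluoromethanesulfonic anhydride O=S(=O)(OS(=O)(=O)C(F)(F)F)C(F)(F)F
Why: O-silylation followed by bromine–lithium exchange triggers a 1,3 O-to-C silyl shift (retro-Brook rearrangement) that places silicon ortho to the phenoxide, which is trapped as the triflate, and one equivalent of n-BuLi should leave the second bromine in place.

Step 2
Reactants: 4 2-bromo-4-chloro-6-(trimethylsilyl)phenyl trifluoromethanesulfonate
Product: 5 4-chloro-2-(4,4,5,5-tetramethyl-1,3,2-dioxaborolan-2-yl)-6-(trimethylsilyl)phenyl trifluoromethanesulfonate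
Conditions: B2pin2, PdCl2(dppf) (5 mol%), KOAc, 1,4-dioxane, 80 °C
Reagents that add atoms: bis(pinacolato)diboron CC1(C)OB(OC1(C)C)B1OC(C)(C)C(C)(C)O1
Why: Miyaura borylation, in which zerovalent palladium should insert into the C–Br bond in preference to the C–Cl bond and to the triflate shielded by two ortho substituents, while acetate is too weak a base to desilylate.

Step 3
Reactants: 5 4-chloro-2-(pinacolboryl)-6-(trimethylsilyl)phenyl trifluoromethanesulfonate; 6 3-methylbut-2-enal (prenal)
Product: 10 6-chloro-2,2-dimethyl-8-(4,4,5,5-tetramethyl-1,3,2-dioxaborolan-2-yl)-2H-chromene, via aryne 7 (not isolated), via benzoxete 8 (not isolated), via ortho-quinone methide 9 (not isolated)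
Conditions: CsF (3 equiv), 6 (4 equiv), MeCN, 0 °C to rt
Reagents that add atoms: 3-methylbut-2-enal (6) CC(C)=CC=O
Why: Fluoride removes the trimethylsilyl group and triflate leaves, giving aryne 7, whose triple bond lies between the future C3' and C4' of ring B and is flanked on the C4' side by the boron-bearing C5'. The carbonyl oxygen of prenal adds to C4' and the aryl anion at C3' closes on the carbonyl carbon (stepwise [2+2]) to benzoxete 8, which opens by a 4π-electrocyclic reaction to ortho-quinone methide 9; the 1-oxatriene of 9 then closes ring D by a thermal disrotatory oxa-6π-electrocyclization that forms the O–C(CH3)2 bond and restores the aromaticity of ring B. The closest known reaction type is the annulation of arynes with α,β-unsaturated aldehydes to 2H-chromenes, combined with the ortho-selective addition of heteroatom nucleophiles to 3-borylarynes. No stereocenter is formed, because the new sp3 carbon carries two methyl groups and the benzoxete carbon returns to sp2. The step needs regioselectivity (oxygen beside boron), which has not been tested for this annulation on a borylaryne: the electropositive boryl group should distort the aryne so that the carbon next to it is the electrophilic one and negative charge develops at the remote carbon, the Lewis-acidic boron can pre-coordinate the carbonyl oxygen, and the substituted carbonyl carbon avoids the pinacol ester, so electronic and steric effects point the same way. It also needs chemoselectivity, which should hold because fluoride binds boron only reversibly, the aryl chloride is inert, and the intramolecular closure of 9 should be faster than its capture by a second aldehyde or aryne.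

Step 4
Reactants: 10 6-chloro-2,2-dimethyl-8-(pinacolboryl)-2H-chromene; 11 1-bromo-3-methylbut-2-ene (prenyl bromide)
Product: 12 6-chloro-2,2-dimethyl-8-(3-methylbut-2-en-1-yl)-2H-chromene
Conditions: 11 (2 equiv), Pd(PPh3)4 (5 mol%), K2CO3, THF/H2O (10:1), 60 °C
Reagents that add atoms: prenyl bromide (11) CC(C)=CCBr
Why: Suzuki–Miyaura allylation, in which zerovalent palladium ionises prenyl bromide to a π-prenyl complex, the boronate transfers the aryl group and reductive elimination at the unsubstituted allyl terminus should give the linear prenyl arene, while the aryl chloride does not react with this catalyst.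

Step 5
Reactants: 12 6-chloro-2,2-dimethyl-8-(3-methylbut-2-en-1-yl)-2H-chromene
Product: 13 [2,2-dimethyl-8-(3-methylbut-2-en-1-yl)-2H-chromen-6-yl]boronic acid
Conditions: B2(OH)4, Pd(OAc)2 (2 mol%), XPhos (4 mol%), KOAc, EtOH, 80 °C
Reagents that add atoms: tetrahydroxydiboron OB(O)B(O)O
Why: Miyaura-type borylation of an aryl chloride with tetrahydroxydiboron under a bulky biarylphosphine palladium catalyst should give the free boronic acid directly without touching the two alkenes.

Step 6
Reactants: 14 5,7-dihydroxy-4H-chromen-4-one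
Product: 15 5-hydroxy-7-(methoxymethoxy)-4H-chromen-4-one
Conditions: MOMCl (1.1 equiv), DIPEA, CH2Cl2/DMF, 0 °C to rt
Reagents that add atoms: chloromethyl methyl ether COCCl
Why: Selective Williamson-type O-alkylation of the more acidic, non-chelated 7-hydroxyl, the 5-hydroxyl being held in a hydrogen bond to the C4 carbonyl.

Step 7
Reactants: 15 5-hydroxy-7-(methoxymethoxy)-4H-chromen-4-one; 16 3-methylbut-2-en-1-ol (prenol)
Product: 17 7-(methoxymethoxy)-5-[(3-methylbut-2-en-1-yl)oxy]-4H-chromen-4-one
Conditions: 16, PPh3, DIAD, THF, 0 °C to rt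
Reagents that add atoms: 3-methylbut-2-en-1-ol (16) CC(C)=CCO
Why: Mitsunobu etherification alkylates the hydrogen-bonded 5-hydroxyl under neutral conditions at the primary carbon of prenol and avoids the C-alkylation seen with prenyl halides and base.

Step 8
Reactants: 17 7-(methoxymethoxy)-5-[(3-methylbut-2-en-1-yl)oxy]-4H-chromen-4-one
Product: 20 5-hydroxy-7-(methoxymethoxy)-8-(3-methylbut-2-en-1-yl)-4H-chromen-4-one, via Claisen dienone 18 (not isolated), via Cope dienone 19 (not isolated)
Conditions: Eu(fod)3 (10 mol%), CHCl3, 60 °C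
Reagents that add atoms: none
Why: Lewis-acid-catalysed tandem Claisen–Cope rearrangement, in which a first [3,3] shift delivers a 1,1-dimethylallyl group to C6 and a second [3,3] shift carries it as a linear prenyl group to C8 before enolisation, a sequence with close precedent for 5-O-prenyl flavonoids.

Step 9
Reactants: 20 5-hydroxy-7-(methoxymethoxy)-8-(3-methylbut-2-en-1-yl)-4H-chromen-4-one
Product: 21 5,7-bis(methoxymethoxy)-8-(3-methylbut-2-en-1-yl)-4H-chromen-4-one
Conditions: NaH, MOMCl, DMF, 0 °C
Reagents that add atoms: chloromethyl methyl ether COCCl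
Why: Williamson-type alkylation of the chelated 5-phenoxide, generated irreversibly with NaH, masks the hydroxy-ketone chelating site that could bind palladium in step 10.

Step 10
Reactants: 21 5,7-bis(methoxymethoxy)-8-(3-methylbut-2-en-1-yl)-4H-chromen-4-one; 13 [2,2-dimethyl-8-(3-methylbut-2-en-1-yl)-2H-chromen-6-yl]boronic acid
Product: 22 (2S)-2-[2,2-dimethyl-8-(3-methylbut-2-en-1-yl)-2H-chromen-6-yl]-5,7-bis(methoxymethoxy)-8-(3-methylbut-2-en-1-yl)chroman-4-one
Conditions: 13 (2 equiv), Pd(OCOCF3)2 (5 mol%), (R)-4-tert-butyl-2-(pyridin-2-yl)-4,5-dihydrooxazole (6 mol%), NH4PF6 (30 mol%), H2O (5 equiv), ClCH2CH2Cl, 60 °C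
Reagents that add atoms: none
Why: Palladium-catalysed asymmetric conjugate addition of an arylboronic acid to a chromone, in which transmetalation to cationic divalent palladium, enantiodetermining insertion of the C2=C3 bond into the Pd–aryl bond on the face left open by the tert-butyl group of the ligand and protonolysis of the palladium enolate set C2, the (R)-ligand being expected to give the (2S)-configuration.

Step 11
Reactants: 22 (2S)-bis(methoxymethyl) ether of the target
Product: 23 Maackiaflavanone B, (2S)-2-[2,2-dimethyl-8-(3-methylbut-2-en-1-yl)-2H-chromen-6-yl]-5,7-dihydroxy-8-(3-methylbut-2-en-1-yl)chroman-4-one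
Conditions: 3 M HCl (aq), MeOH/THF, 40 °C, stopped at full conversion
Reagents that add atoms: none
Why: Acid-catalysed acetal exchange with methanol should remove both methoxymethyl groups under dilute-acid conditions of the kind used for prenylated flavanone methoxymethyl ethers, and C2 should not epimerise because ring opening to the chalcone needs base.

**Compound list**

1 | 2,6-dibromo-4-chlorophenol | Oc1c(Br)cc(Cl)cc1Br | starting material
2 | (2,6-dibromo-4-chlorophenoxy)trimethylsilane | C[Si](C)(C)Oc1c(Br)cc(Cl)cc1Br | intermediate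
3 | lithium 2-bromo-4-chloro-6-(trimethylsilyl)phenolate | [Li+].[O-]c1c(Br)cc(Cl)cc1[Si](C)(C)C | intermediate
4 | 2-bromo-4-chloro-6-(trimethylsilyl)phenyl trifluoromethanesulfonate | C[Si](C)(C)c1cc(Cl)cc(Br)c1OS(=O)(=O)C(F)(F)F | intermediate
5 | 4-chloro-2-(4,4,5,5-tetramethyl-1,3,2-dioxaborolan-2-yl)-6-(trimethylsilyl)phenyl trifluoromethanesulfonate | C[Si](C)(C)c1cc(Cl)cc(B2OC(C)(C)C(C)(C)O2)c1OS(=O)(=O)C(F)(F)F | intermediate
6 | 3-methylbut-2-enal (prenal) | CC(C)=CC=O | starting material
7 | 2-(5-chloro-2,3-didehydrophenyl)-4,4,5,5-tetramethyl-1,3,2-dioxaborolane (aryne) | C1#CC=C(Cl)C=C1B1OC(C)(C)C(C)(C)O1 | intermediate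
8 | 4-chloro-2-(2-methylprop-1-en-1-yl)-6-(pinacolboryl)-2H-benzoxete (racemic) | CC(C)=CC1Oc2c1cc(Cl)cc2B1OC(C)(C)C(C)(C)O1 | intermediate
9 | 4-chloro-6-(3-methylbut-2-en-1-ylidene)-2-(pinacolboryl)cyclohexa-2,4-dien-1-one (ortho-quinone methide) | O=C1C(=CC=C(C)C)C=C(Cl)C=C1B1OC(C)(C)C(C)(C)O1 | intermediate
10 | 6-chloro-2,2-dimethyl-8-(4,4,5,5-tetramethyl-1,3,2-dioxaborolan-2-yl)-2H-chromene | CC1(C)C=Cc2cc(Cl)cc(B3OC(C)(C)C(C)(C)O3)c2O1 | intermediate
11 | 1-bromo-3-methylbut-2-ene (prenyl bromide) | CC(C)=CCBr | starting material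
12 | 6-chloro-2,2-dimethyl-8-(3-methylbut-2-en-1-yl)-2H-chromene | CC(C)=CCc1cc(Cl)cc2c1OC(C)(C)C=C2 | intermediate
13 | [2,2-dimethyl-8-(3-methylbut-2-en-1-yl)-2H-chromen-6-yl]boronic acid | CC(C)=CCc1cc(B(O)O)cc2c1OC(C)(C)C=C2 | intermediate
14 | 5,7-dihydroxy-4H-chromen-4-one | O=c1ccoc2cc(O)cc(O)c12 | starting material
15 | 5-hydroxy-7-(methoxymethoxy)-4H-chromen-4-one | O=c1ccoc2cc(OCOC)cc(O)c12 | intermediate
16 | 3-methylbut-2-en-1-ol (prenol) | CC(C)=CCO | starting material
17 | 7-(methoxymethoxy)-5-[(3-methylbut-2-en-1-yl)oxy]-4H-chromen-4-one | O=c1ccoc2cc(OCOC)cc(OCC=C(C)C)c12 | intermediate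
18 | 7-(methoxymethoxy)-6-(2-methylbut-3-en-2-yl)-4H-chromene-4,5(6H)-dione (racemic) | O=C1C=COC2=C1C(=O)C(C(C)(C)C=C)C(OCOC)=C2 | intermediate
19 | 7-(methoxymethoxy)-8-(3-methylbut-2-en-1-yl)-4H-chromene-4,5(8H)-dione (racemic) | O=C1C=COC2=C1C(=O)C=C(OCOC)C2CC=C(C)C | intermediate
20 | 5-hydroxy-7-(methoxymethoxy)-8-(3-methylbut-2-en-1-yl)-4H-chromen-4-one | O=c1ccoc2c(CC=C(C)C)c(OCOC)cc(O)c12 | intermediate
21 | 5,7-bis(methoxymethoxy)-8-(3-methylbut-2-en-1-yl)-4H-chromen-4-one | O=c1ccoc2c(CC=C(C)C)c(OCOC)cc(OCOC)c12 | intermediate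
22 | (2S)-2-[2,2-dimethyl-8-(3-methylbut-2-en-1-yl)-2H-chromen-6-yl]-5,7-bis(methoxymethoxy)-8-(3-methylbut-2-en-1-yl)chroman-4-one | CC(C)=CCc1cc([C@@H]2CC(=O)c3c(OCOC)cc(OCOC)c(CC=C(C)C)c3O2)cc2c1OC(C)(C)C=C2 | intermediate
23 | Maackiaflavanone B, (2S)-2-[2,2-dimethyl-8-(3-methylbut-2-en-1-yl)-2H-chromen-6-yl]-5,7-dihydroxy-8-(3-methylbut-2-en-1-yl)chroman-4-one | CC(C)=CCc1cc([C@@H]2CC(=O)c3c(O)cc(O)c(CC=C(C)C)c3O2)cc2c1OC(C)(C)C=C2 | target

**Step count and risks**

Total steps: 11. Longest linear sequence: 7 steps (steps 1 to 5, then 10 and 11); steps 6 to 9 form the second branch.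

Most likely to fail, step 3: the carbonyl oxygen may add to the aryne carbon remote from boron (loss of regiocontrol), fluoride may degrade the boronate, or prenal may self-condense under basic fluoride. The fallback uses known chemistry and sets out from 1 and 6. Treatment of 1 with n-BuLi (2.1 equiv, THF, −78 °C) gives the ortho-lithiated phenoxide, which adds 1,2 to prenal 6 to give racemic 2-bromo-4-chloro-6-(1-hydroxy-3-methylbut-2-en-1-yl)phenol F1. Warming F1 with catalytic PPTS in toluene causes dehydration and in-situ oxa-6π ring closure to 8-bromo-6-chloro-2,2-dimethyl-2H-chromene F2, with the oxygen position fixed by the phenol. Miyaura borylation of F2 (B2pin2, PdCl2(dppf), KOAc, dioxane, 80 °C) selectively at bromine returns the route at 10.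

Second, step 10: facial discrimination may be insufficient with the 5-alkoxy-8-alkyl chromone, and the aryl transfer may be slowed by protodeboronation. The fallback sets out from 13 and 21 and separates bond formation from stereocontrol. Addition under an achiral catalyst (Pd(OCOCF3)2, 2,2'-bipyridine, NH4PF6, H2O, ClCH2CH2Cl, 60 °C) gives the racemic flavanone F3. Kinetic resolution by asymmetric transfer hydrogenation (RuCl(p-cymene)[(R,R)-TsDPEN], HCO2H/Et3N) should reduce the (2R)-enantiomer to the cis-carbinol (2R,4R)-2-[2,2-dimethyl-8-(3-methylbut-2-en-1-yl)-2H-chromen-6-yl]-5,7-bis(methoxymethoxy)-8-(3-methylbut-2-en-1-yl)chroman-4-ol F4. The unreduced (2S)-ketone is separated by chromatography and returns the route at 22.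

Third, step 11: acid may trigger cyclisation of the C8 prenyl group onto the freed 7-hydroxyl or addition of methanol to the ring-D alkene before both acetals are gone. The fallback changes the protecting-group plan to esters removed under neutral conditions and sets out from 14.
- Ac2O (1 equiv) in pyridine at 0 °C gives 5-hydroxy-4-oxo-4H-chromen-7-yl acetate F5.
- Mitsunobu reaction with 16 gives 5-[(3-methylbut-2-en-1-yl)oxy]-4-oxo-4H-chromen-7-yl acetate F6.
- Eu(fod)3 in CHCl3 at 60 °C gives 5-hydroxy-8-(3-methylbut-2-en-1-yl)-4-oxo-4H-chromen-7-yl acetate F7.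
- Ac2O, Et3N and catalytic DMAP give 8-(3-methylbut-2-en-1-yl)-4-oxo-4H-chromene-5,7-diyl diacetate F8.
- The conditions of step 10 with 13 give (2S)-2-[2,2-dimethyl-8-(3-methylbut-2-en-1-yl)-2H-chromen-6-yl]-8-(3-methylbut-2-en-1-yl)-4-oxochroman-5,7-diyl diacetate F9.
- NH4OAc in aqueous methanol at rt cleaves both aryl acetates and returns the route at 23.

**Further compounds**

F1 | step 3 | 2-bromo-4-chloro-6-(1-hydroxy-3-methylbut-2-en-1-yl)phenol (racemic) | CC(C)=CC(O)c1cc(Cl)cc(Br)c1O
F2 | step 3 | 8-bromo-6-chloro-2,2-dimethyl-2H-chromene | CC1(C)C=Cc2cc(Cl)cc(Br)c2O1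
F3 | step 10 | racemic 2-[2,2-dimethyl-8-(3-methylbut-2-en-1-yl)-2H-chromen-6-yl]-5,7-bis(methoxymethoxy)-8-(3-methylbut-2-en-1-yl)chroman-4-one | CC(C)=CCc1cc(C2CC(=O)c3c(OCOC)cc(OCOC)c(CC=C(C)C)c3O2)cc2c1OC(C)(C)C=C2
F4 | step 10 | (2R,4R)-2-[2,2-dimethyl-8-(3-methylbut-2-en-1-yl)-2H-chromen-6-yl]-5,7-bis(methoxymethoxy)-8-(3-methylbut-2-en-1-yl)chroman-4-ol | CC(C)=CCc1cc([C@H]2C[C@@H](O)c3c(OCOC)cc(OCOC)c(CC=C(C)C)c3O2)cc2c1OC(C)(C)C=C2
F5 | step 11 | 5-hydroxy-4-oxo-4H-chromen-7-yl acetate | O=c1ccoc2cc(OC(C)=O)cc(O)c12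
F6 | step 11 | 5-[(3-methylbut-2-en-1-yl)oxy]-4-oxo-4H-chromen-7-yl acetate | O=c1ccoc2cc(OC(C)=O)cc(OCC=C(C)C)c12
F7 | step 11 | 5-hydroxy-8-(3-methylbut-2-en-1-yl)-4-oxo-4H-chromen-7-yl acetate | O=c1ccoc2c(CC=C(C)C)c(OC(C)=O)cc(O)c12
F8 | step 11 | 8-(3-methylbut-2-en-1-yl)-4-oxo-4H-chromene-5,7-diyl diacetate | O=c1ccoc2c(CC=C(C)C)c(OC(C)=O)cc(OC(C)=O)c12
F9 | step 11 | (2S)-2-[2,2-dimethyl-8-(3-methylbut-2-en-1-yl)-2H-chromen-6-yl]-8-(3-methylbut-2-en-1-yl)-4-oxochroman-5,7-diyl diacetate | CC(C)=CCc1cc([C@@H]2CC(=O)c3c(OC(C)=O)cc(OC(C)=O)c(CC=C(C)C)c3O2)cc2c1OC(C)(C)C=C2
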